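**Assumption:** germacrane numbering is used throughout (lactone C12(=O)–O–C8, ketone C5, isobutyrates on O6 and O9, hydroxyls on C2 and C10, so the target is 2S,4S,6S,7R,8R,9S,10S), and the target is taken as the open 5-keto-2-hydroxy form of the SMILES.

## Retrosynthetic overview

1. Target ⇐ desilylation and bis-isobutyrylation of a macrocyclic C2-silylated triol-ketone; O2 is masked so only O6 and O9 are acylated.
2. Ten-membered ring ⇐ C6–C7 bond, the bond formed when farnesyl diphosphate closes to a germacrene, with C13 ending as the exo-methylene. It is made by an intramolecular Cr(II) Barbier (Nozaki–Hiyama) addition of a 3-(bromomethyl)butenolide to a tethered α-keto aldehyde, which sets C6 and C7.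
3. Lactone ⇐ acylation of O8 by the C11–C13 acrylate unit, then ring-closing metathesis; C8/C9 come from a Brown γ-alkoxyallylboration.
4. Chain ⇐ C5–C6 by dithiane acylation of a γ-lactone; C2–C3 by Fukuyama coupling (C4 from a commercial bromoester); C1–C10 by a Cu–box pyruvate aldol; C2 by hydroxyl-directed reduction.
5. Ring order: butenolide first (step 11), ten-membered carbocycle second (step 13).

## Route

Step 1
Reactants: 1 S-ethyl thioacetate
Product: 2 1-(ethylsulfanyl)-1-(trimethylsilyloxy)ethene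
Conditions: LDA, THF, −78 °C; TMSCl; distil
Reagents that add atoms: chlorotrimethylsilane, C[Si](C)(C)Cl
Why: Kinetic enolisation of the thioester and O-silylation give the silyl ketene thioacetal (no stereocentre).

Step 2
Reactants: 2 1-(ethylsulfanyl)-1-(trimethylsilyloxy)ethene; 3 isopropyl pyruvate
Product: 5 isopropyl (S)-4-(ethylsulfanyl)-2-hydroxy-2-methyl-4-oxobutanoate, via TMS ether 4 (not isolated)
Conditions: [Cu((S,S)-t-Bu-box)](OTf)2 (10 mol %), THF, −78 °C; then 1 M HCl
Reagents that add atoms: none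
Why: Evans Cu(II)–bis(oxazoline) Mukaiyama aldol to the chelated pyruvate; the ligand shields one ketone face of the square-planar chelate and sets the tertiary carbinol C10 as S, as known for thioacetate ketene acetals with pyruvate esters.

Step 3
Reactants: 5 isopropyl (S)-4-(ethylsulfanyl)-2-hydroxy-2-methyl-4-oxobutanoate; 6 methyl (R)-3-bromo-2-methylpropanoate
Product: 8 1-isopropyl 7-methyl (2S,6S)-2-hydroxy-2,6-dimethyl-4-oxoheptanedioate, via alkylzinc bromide 7 (not isolated)
Conditions: 6, Zn dust, I2 (cat.), DMA, 80 °C; then 5, PdCl2(PPh3)2 (5 mol %), PhMe, rt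
Reagents that add atoms: none
Why: Fukuyama coupling (Pd-catalysed acylation of an alkylzinc halide by a thioester) makes C2–C3; the zinc homoenolate cannot enolise, so C4 is carried through unchanged, and both esters and the free OH are tolerated.

Step 4
Reactants: 8 1-isopropyl 7-methyl (2S,6S)-2-hydroxy-2,6-dimethyl-4-oxoheptanedioate
Product: 10 isopropyl (S)-2-hydroxy-2-methyl-3-[(2S,4S)-4-methyl-5-oxooxolan-2-yl]propanoate, via diol diester 9 (not isolated)
Conditions: Me4NBH(OAc)3, MeCN/AcOH (1:1), −30 °C; then PPTS (cat.), PhMe, 50 °C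
Reagents that add atoms: none
Why: Evans–Saksena hydroxyl-directed reduction delivers hydride within a chair in which the C10 methyl is expected to sit equatorial and the flat ester axial, giving 2S (O2 and O10 syn along the C9–C3 chain); acid then lactonises O2 onto the unhindered methyl ester only.

Step 5
Reactants: 10 isopropyl (S)-2-hydroxy-2-methyl-3-[(2S,4S)-4-methyl-5-oxooxolan-2-yl]propanoate; 11 1,3-dithiane
Product: 13 isopropyl (2S,4S,6S)-7-(1,3-dithian-2-yl)-2,4-dihydroxy-2,6-dimethyl-7-oxoheptanoate, via 2-lithio-1,3-dithiane 12 (not isolated)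
Conditions: 11 (3.3 equiv), n-BuLi, THF, −30 °C; then 10, −78 °C; aq. NH4Cl
Reagents that add atoms: none
Why: Corey–Seebach acylation of the lithiodithiane by the γ-lactone installs C6 as a masked aldehyde; the acyl dithiane is deprotonated at the dithiane carbon, which stops a second addition and protects C4, and the hindered isopropyl ester next to the C10 alkoxide is left alone.

Step 6
Reactants: 13 isopropyl (2S,4S,6S)-7-(1,3-dithian-2-yl)-2,4-dihydroxy-2,6-dimethyl-7-oxoheptanoate
Product: 14 isopropyl (2S,4S,6S)-4-[(tert-butyldimethylsilyl)oxy]-7-(1,3-dithian-2-yl)-2-hydroxy-2,6-dimethyl-7-oxoheptanoate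
Conditions: TBSCl, imidazole, DMF, rt
Reagents that add atoms: tert-butyldimethylsilyl chloride, CC(C)(C)[Si](C)(C)Cl
Why: Selective silylation of the only secondary hydroxyl (tertiary C10–OH is inert to TBSCl/imidazole), which also pulls any 2,5-hemiketal over to the open keto form.

Step 7
Reactants: 14 isopropyl (2S,4S,6S)-4-[(tert-butyldimethylsilyl)oxy]-7-(1,3-dithian-2-yl)-2-hydroxy-2,6-dimethyl-7-oxoheptanoate
Product: 16 (2S,4S,6S)-4-[(tert-butyldimethylsilyl)oxy]-7-(1,3-dithian-2-yl)-2-hydroxy-2,6-dimethyl-7-oxoheptanal, via dilithium enolate alkoxide 15 (not isolated)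
Conditions: LiHMDS (2.2 equiv), THF, −78 °C; then DIBAL-H (3 equiv), −78 → −40 °C; aq. Rochelle salt
Reagents that add atoms: none
Why: In situ enolate protection of the ketone (deprotonation at the doubly activated dithiane C–H, not at C4) followed by DIBAL half-reduction of the alkoxide-chelated isopropyl ester, whose aluminium hemiacetal collapses to the aldehyde only on work-up.

Step 8
Reactants: 16 (2S,4S,6S)-4-[(tert-butyldimethylsilyl)oxy]-7-(1,3-dithian-2-yl)-2-hydroxy-2,6-dimethyl-7-oxoheptanal; 17 allyl methoxymethyl ether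
Product: 20 (2S,4S,6S,7S,8R)-4-[(tert-butyldimethylsilyl)oxy]-1-(1,3-dithian-2-yl)-6,7-dihydroxy-8-(methoxymethoxy)-2,6-dimethyldec-9-en-1-one, via alkoxyallyllithium 18 (not isolated), via alkoxyallylborane 19 (not isolated)
Conditions: 17 (2.5 equiv), s-BuLi, THF, −78 °C; (−)-Ipc2BOMe; BF3·OEt2; then 16, −78 °C; ethanolamine work-up
Reagents that add atoms: none
Why: Brown (Z)-γ-alkoxyallylboration through a chair Zimmerman–Traxler transition state gives the syn C8/C9 pair, and the (+)-α-pinene-derived reagent attacks the aldehyde Si face (reagent control), setting 8R,9S; the hindered ketone does not compete.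

Step 9
Reactants: 20 (2S,4S,6S,7S,8R)-4-[(tert-butyldimethylsilyl)oxy]-1-(1,3-dithian-2-yl)-6,7-dihydroxy-8-(methoxymethoxy)-2,6-dimethyldec-9-en-1-one
Product: 21 (2S,4S,6S,7S,8R)-4-[(tert-butyldimethylsilyl)oxy]-1-(1,3-dithian-2-yl)-6,7,8-trihydroxy-2,6-dimethyldec-9-en-1-one
Conditions: Me2BBr, CH2Cl2, −78 °C; then THF/aq. NaHCO3
Reagents that add atoms: none
Why: Lewis-acid cleavage of the MOM acetal (Guindon conditions) at −78 °C leaves the secondary TBS ether, the dithiane and the ketone untouched.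

Step 10
Reactants: 21 (2S,4S,6S,7S,8R)-4-[(tert-butyldimethylsilyl)oxy]-1-(1,3-dithian-2-yl)-6,7,8-trihydroxy-2,6-dimethyldec-9-en-1-one; 22 2-(bromomethyl)acrylic acid
Product: 24 (3R,4S,5S,7S,9S)-7-[(tert-butyldimethylsilyl)oxy]-10-(1,3-dithian-2-yl)-4,5-dihydroxy-5,9-dimethyl-10-oxodec-1-en-3-yl 2-(bromomethyl)acrylate, via acid chloride 23 (not isolated)
Conditions: 22, (COCl)2, DMF (cat.), CH2Cl2, 0 °C; then 21, 2,4,6-collidine, CH2Cl2, −78 → −30 °C
Reagents that add atoms: none
Why: Site-selective O-acylation: the allylic C8–OH is the only unhindered hydroxyl (C9–OH is flanked by quaternary C10, C10–OH is tertiary), and a hindered pyridine base avoids SN2′ attack on the bromomethyl acrylate.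

Step 11
Reactants: 24 (3R,4S,5S,7S,9S)-7-[(tert-butyldimethylsilyl)oxy]-10-(1,3-dithian-2-yl)-4,5-dihydroxy-5,9-dimethyl-10-oxodec-1-en-3-yl 2-(bromomethyl)acrylate
Product: 25 (5R)-3-(bromomethyl)-5-[(1S,2S,4S,6S)-4-[(tert-butyldimethylsilyl)oxy]-7-(1,3-dithian-2-yl)-1,2-dihydroxy-2,6-dimethyl-7-oxoheptyl]furan-2(5H)-one
Conditions: Hoveyda–Grubbs II (10 mol %), PhMe (5 mM), 80 °C
Reagents that add atoms: none
Why: Ring-closing metathesis of an allyl 2-substituted acrylate closes the butenolide (C7=C11) under neutral conditions, so the base-sensitive C8 centre is not touched.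

Step 12
Reactants: 25 (5R)-3-(bromomethyl)-5-[(1S,2S,4S,6S)-4-[(tert-butyldimethylsilyl)oxy]-7-(1,3-dithian-2-yl)-1,2-dihydroxy-2,6-dimethyl-7-oxoheptyl]furan-2(5H)-one
Product: 26 (5R)-3-(bromomethyl)-5-[(1S,2S,4S,6S)-4-[(tert-butyldimethylsilyl)oxy]-1,2-dihydroxy-2,6-dimethyl-7,8-dioxooctyl]furan-2(5H)-one
Conditions: NBS, 2,6-lutidine, acetone/H2O (9:1), −10 °C, 10 min; Na2S2O3; dry azeotropically
Reagents that add atoms: water, O
Why: Corey–Erickson oxidative hydrolysis of the acyl dithiane unveils the α-keto aldehyde in a brief, buffered step that spares the vicinal diol, the allylic bromide and the butenolide.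

Step 13
Reactants: 26 (5R)-3-(bromomethyl)-5-[(1S,2S,4S,6S)-4-[(tert-butyldimethylsilyl)oxy]-1,2-dihydroxy-2,6-dimethyl-7,8-dioxooctyl]furan-2(5H)-one
Product: 28 (2S,4S,6S,7S,8R,9S,10S)-2-[(tert-butyldimethylsilyl)oxy]-6,9,10-trihydroxy-5-oxogermacr-11(13)-en-12,8-olide, via allylchromium species 27 (not isolated)
Conditions: CrCl2 (10 equiv), THF, 4 Å MS, rt, syringe-pump addition of 26 (final 2 mM); aq. work-up
Reagents that add atoms: none
Why: Proposed new method: Cr(II) inserts into the allylic bromide to give a cyclic, E-configured γ-substituted allylchromium(III) that adds through its γ-carbon (C7) to the more electrophilic aldehyde carbonyl via a chair Zimmerman–Traxler transition state, anti to the C8 side chain (trans-lactone, 7S) and with the E-crotyl-type relationship that gives 6S, closing the ten-membered ring and regenerating the exo-methylene; the closest known chemistry is the intermolecular Cr/Zn/In Barbier allylation of aldehydes with 3-(bromomethyl)furan-2(5H)-one and the Nozaki–Hiyama macrocyclisations of 2-(bromomethyl)acrylates used for germacranolides.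

Step 14
Reactants: 28 (2S,4S,6S,7S,8R,9S,10S)-2-[(tert-butyldimethylsilyl)oxy]-6,9,10-trihydroxy-5-oxogermacr-11(13)-en-12,8-olide
Product: 29 (2S,4S,6S,7R,8R,9S,10S)-2-[(tert-butyldimethylsilyl)oxy]-10-hydroxy-6,9-bis(isobutyryloxy)-5-oxogermacr-11(13)-en-12,8-olide
Conditions: (i-PrCO)2O, DMAP (cat.), pyridine, CH2Cl2, 0 °C → rt
Reagents that add atoms: isobutyric anhydride, CC(C)C(=O)OC(=O)C(C)C
Why: DMAP-catalysed acylation esterifies both secondary hydroxyls (O6, O9) in one step, while the tertiary C10–OH does not react and O2 is silylated.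

Step 15
Reactants: 29 (2S,4S,6S,7R,8R,9S,10S)-2-[(tert-butyldimethylsilyl)oxy]-10-hydroxy-6,9-bis(isobutyryloxy)-5-oxogermacr-11(13)-en-12,8-olide
Product: 30 (2S,4S,6S,7R,8R,9S,10S)-2,10-dihydroxy-6,9-bis(isobutyryloxy)-5-oxogermacr-11(13)-en-12,8-olide
Conditions: HF·pyridine, THF/pyridine, 0 °C → rt
Reagents that add atoms: none
Why: Buffered fluoride desilylation frees C2–OH without touching the α-methylene lactone, the isobutyrates or the epimerisable C4/C6 centres.

## Compound list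

1 | S-ethyl thioacetate | CCSC(C)=O | starting material
2 | 1-(ethylsulfanyl)-1-(trimethylsilyloxy)ethene | C=C(SCC)O[Si](C)(C)C | intermediate
3 | isopropyl pyruvate | CC(=O)C(=O)OC(C)C | starting material
4 | TMS ether of 5 (Mukaiyama aldol adduct) | CCSC(=O)C[C@](C)(O[Si](C)(C)C)C(=O)OC(C)C | intermediate
5 | isopropyl (S)-4-(ethylsulfanyl)-2-hydroxy-2-methyl-4-oxobutanoate | CCSC(=O)C[C@](C)(O)C(=O)OC(C)C | intermediate
6 | methyl (R)-3-bromo-2-methylpropanoate | COC(=O)[C@@H](C)CBr | starting material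
7 | [(2R)-3-methoxy-2-methyl-3-oxopropyl]zinc bromide | COC(=O)[C@@H](C)C[Zn]Br | intermediate
8 | 1-isopropyl 7-methyl (2S,6S)-2-hydroxy-2,6-dimethyl-4-oxoheptanedioate | COC(=O)[C@@H](C)CC(=O)C[C@](C)(O)C(=O)OC(C)C | intermediate
9 | 1-isopropyl 7-methyl (2S,4S,6S)-2,4-dihydroxy-2,6-dimethylheptanedioate | COC(=O)[C@@H](C)C[C@H](O)C[C@](C)(O)C(=O)OC(C)C | intermediate
10 | isopropyl (S)-2-hydroxy-2-methyl-3-[(2S,4S)-4-methyl-5-oxooxolan-2-yl]propanoate (cis-lactone) | O=C1[C@@H](C)C[C@H](O1)C[C@](C)(O)C(=O)OC(C)C | intermediate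
11 | 1,3-dithiane | C1CSCSC1 | starting material
12 | 2-lithio-1,3-dithiane | [Li]C1SCCCS1 | intermediate
13 | isopropyl (2S,4S,6S)-7-(1,3-dithian-2-yl)-2,4-dihydroxy-2,6-dimethyl-7-oxoheptanoate | O=C(C1SCCCS1)[C@@H](C)C[C@H](O)C[C@](C)(O)C(=O)OC(C)C | intermediate
14 | isopropyl (2S,4S,6S)-4-[(tert-butyldimethylsilyl)oxy]-7-(1,3-dithian-2-yl)-2-hydroxy-2,6-dimethyl-7-oxoheptanoate | O=C(C1SCCCS1)[C@@H](C)C[C@H](O[Si](C)(C)C(C)(C)C)C[C@](C)(O)C(=O)OC(C)C | intermediate
15 | dilithium salt of 14 (C10 alkoxide, C5/C6 dithianylidene enolate) | [Li]OC(=C1SCCCS1)[C@@H](C)C[C@H](O[Si](C)(C)C(C)(C)C)C[C@](C)(O[Li])C(=O)OC(C)C | intermediate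
16 | (2S,4S,6S)-4-[(tert-butyldimethylsilyl)oxy]-7-(1,3-dithian-2-yl)-2-hydroxy-2,6-dimethyl-7-oxoheptanal | O=C(C1SCCCS1)[C@@H](C)C[C@H](O[Si](C)(C)C(C)(C)C)C[C@](C)(O)C=O | intermediate
17 | allyl methoxymethyl ether | C=CCOCOC | starting material
18 | (Z)-3-(methoxymethoxy)allyllithium | [Li]C/C=C\OCOC | intermediate
19 | [(Z)-3-(methoxymethoxy)allyl]bis(isopinocampheyl)borane (Ipc from (+)-α-pinene) | COCO/C=C\CB([C@@H]1C[C@@H]2C[C@H]([C@H]1C)C2(C)C)[C@@H]1C[C@@H]2C[C@H]([C@H]1C)C2(C)C | intermediate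
20 | (2S,4S,6S,7S,8R)-4-[(tert-butyldimethylsilyl)oxy]-1-(1,3-dithian-2-yl)-6,7-dihydroxy-8-(methoxymethoxy)-2,6-dimethyldec-9-en-1-one | O=C(C1SCCCS1)[C@@H](C)C[C@H](O[Si](C)(C)C(C)(C)C)C[C@](C)(O)[C@@H](O)[C@H](OCOC)C=C | intermediate
21 | (2S,4S,6S,7S,8R)-4-[(tert-butyldimethylsilyl)oxy]-1-(1,3-dithian-2-yl)-6,7,8-trihydroxy-2,6-dimethyldec-9-en-1-one | O=C(C1SCCCS1)[C@@H](C)C[C@H](O[Si](C)(C)C(C)(C)C)C[C@](C)(O)[C@@H](O)[C@H](O)C=C | intermediate
22 | 2-(bromomethyl)acrylic acid | C=C(CBr)C(=O)O | starting material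
23 | 2-(bromomethyl)acryloyl chloride | C=C(CBr)C(Cl)=O | intermediate
24 | (3R,4S,5S,7S,9S)-7-[(tert-butyldimethylsilyl)oxy]-10-(1,3-dithian-2-yl)-4,5-dihydroxy-5,9-dimethyl-10-oxodec-1-en-3-yl 2-(bromomethyl)acrylate | O=C(C1SCCCS1)[C@@H](C)C[C@H](O[Si](C)(C)C(C)(C)C)C[C@](C)(O)[C@@H](O)[C@H](OC(=O)C(=C)CBr)C=C | intermediate
25 | (5R)-3-(bromomethyl)-5-[(1S,2S,4S,6S)-4-[(tert-butyldimethylsilyl)oxy]-7-(1,3-dithian-2-yl)-1,2-dihydroxy-2,6-dimethyl-7-oxoheptyl]furan-2(5H)-one | O=C(C1SCCCS1)[C@@H](C)C[C@H](O[Si](C)(C)C(C)(C)C)C[C@](C)(O)[C@@H](O)[C@@H]1OC(=O)C(CBr)=C1 | intermediate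
26 | (5R)-3-(bromomethyl)-5-[(1S,2S,4S,6S)-4-[(tert-butyldimethylsilyl)oxy]-1,2-dihydroxy-2,6-dimethyl-7,8-dioxooctyl]furan-2(5H)-one | O=CC(=O)[C@@H](C)C[C@H](O[Si](C)(C)C(C)(C)C)C[C@](C)(O)[C@@H](O)[C@@H]1OC(=O)C(CBr)=C1 | intermediate
27 | allylchromium(III) dichloride derived from 26 (Cr on C13) | O=CC(=O)[C@@H](C)C[C@H](O[Si](C)(C)C(C)(C)C)C[C@](C)(O)[C@@H](O)[C@@H]1OC(=O)C(C[Cr](Cl)Cl)=C1 | intermediate
28 | (2S,4S,6S,7S,8R,9S,10S)-2-[(tert-butyldimethylsilyl)oxy]-6,9,10-trihydroxy-5-oxogermacr-11(13)-en-12,8-olide | C=C1C(=O)O[C@@H]2[C@@H]1[C@H](O)C(=O)[C@@H](C)C[C@H](O[Si](C)(C)C(C)(C)C)C[C@](C)(O)[C@H]2O | intermediate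
29 | (2S,4S,6S,7R,8R,9S,10S)-2-[(tert-butyldimethylsilyl)oxy]-10-hydroxy-6,9-bis(isobutyryloxy)-5-oxogermacr-11(13)-en-12,8-olide | C=C1C(=O)O[C@@H]2[C@@H]1[C@H](OC(=O)C(C)C)C(=O)[C@@H](C)C[C@H](O[Si](C)(C)C(C)(C)C)C[C@](C)(O)[C@H]2OC(=O)C(C)C | intermediate
30 | (2S,4S,6S,7R,8R,9S,10S)-2,10-dihydroxy-6,9-bis(isobutyryloxy)-5-oxogermacr-11(13)-en-12,8-olide | C=C1C(=O)O[C@@H]2[C@@H]1[C@H](OC(=O)C(C)C)C(=O)[C@@H](C)C[C@H](O)C[C@](C)(O)[C@H]2OC(=O)C(C)C | target

## Step count and risks

Total steps: 15. Longest linear sequence: 15 (1 → 30).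

**Step 13 (macrocyclisation).** Cr(II) may reduce the free 1,2-dicarbonyl, the saturated chain is flexible, and the C6 configuration rests on the macrocyclic transition state.

**Step 4 (C2 configuration).** The sense of the directed reduction depends on whether the C10 methyl or the ester sits equatorial, and the two differ little in size. Fallback: setting out from 8, the ketone is reduced under reagent control with an NADPH-dependent ketoreductase chosen from a screening panel (i-PrOH recycling, pH 7 buffer) to diol 9, and acid lactonisation comes back to the route at 10. This fallback makes no new compound (F0).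

**Step 7 (half-reduction beside a ketone).** The alkoxide-flanked ester may reduce sluggishly or over-reduce. Fallback: setting out from 14, the ketone is protected as its enolate with LiHMDS as before, but the ester is reduced fully with LiAlH4 to the primary alcohol F1; Parikh–Doering oxidation (SO3·pyridine, DMSO, i-Pr2NEt) of the primary hydroxyl then comes back to the route at 16.

Further compounds
F0 | step 4 | none | none
F1 | step 7 | (2S,4S,6S)-4-[(tert-butyldimethylsilyl)oxy]-1-(1,3-dithian-2-yl)-6,7-dihydroxy-2,6-dimethylheptan-1-one | O=C(C1SCCCS1)[C@@H](C)C[C@H](O[Si](C)(C)C(C)(C)C)C[C@](C)(O)CO
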